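## The problem

The target is a trans-2-aryl-3-(hydroxymethyl)-2,3-dihydrobenzofuran neolignan. A guaiacyl ring (ring A) sits on C2 of a dihydrofuran ring (ring C), which is fused to a methoxylated benzene ring (ring B) carrying a 3-sulfooxypropyl chain at C5.

There are two stereocentres, C2 (S) and C3 (R), adjacent and trans. C2 is a benzylic ether carbon that cannot be corrected once set. C3 can be equilibrated while it carries a carbonyl group, and trans is the thermodynamic arrangement, so absolute control is needed at C2 only and C2 can then dictate C3.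

Three hydroxyl functions must be told apart: the ring A phenol, the β-branched primary alcohol on C3, and the unhindered primary alcohol at the chain end. Only the last is sulfated.

Two parts are fragile. The C2–O1 bond is a benzylic ether doubly activated by O1 and the para-oxygenated ring A, so it is open to acid ionisation and to over-reduction. The sulfate monoester is ionic and acid-labile, so it must come late and travel as a salt.

The C2–C3 bond makes the key step possible. C3 is bonded to ring B (at C3a) and to a carbon at carboxyl oxidation level, which is the substitution pattern of a donor–acceptor carbene. C2 is the CH of an aryl benzyl ether whose hydrogen is hydridic, and it lies five atoms from C3 through O1, C7a and C3a.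

C5 of ring B, para to O1, can hold a bromine atom through the sequence and receive the three-carbon chain late by cross-coupling.

## Retrosynthesis

**Sulfate and benzyl groups (18 ⇒ 16 ⇒ 15).** The S–O bond is cut first, since no earlier step would tolerate an ionic, acid-labile sulfate. The two other hydroxyls are masked as benzyl ethers, so one neutral hydrogenolysis of sodium sulfate 16 finishes the synthesis. Alcohol 15 is asked only to have a single free hydroxyl for the sulfation.

**Three-carbon chain (15 ⇒ 14 ⇒ 11 + 13).** The C5–CH2 bond is cut to aryl bromide 11 and alkylborane 13, which comes from allyl silyl ether 12 by hydroboration. A silyl ether on the chain and benzyl ethers elsewhere make the three hydroxyls distinguishable by construction. An aryl–alkyl coupling at C5 is preferred to carrying the chain through the carbene step, because bromine is inert to dirhodium carbenes and keeps an activated O–CH2 site out of the key step.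

**Adjustments at C3 (11 ⇒ 10 ⇒ 9 ⇒ 8).** Benzyl ether 11 comes from alcohol 10, that from trans ester 9 by hydride reduction, and 9 from cis ester 8 by base equilibration. The ester is kept until after the epimerisation because only then is C3–H acidic. The forward steps must leave C2 untouched.

**Ring C (8 ⇒ 7).** The C2–C3 bond is cut to aryldiazoacetate 7. This single cut removes the ring and both stereocentres and leaves an acyclic diaryl ether. It is preferred to an O1–C2 or C3–C3a cut because the absolute configuration then comes from a catalyst acting on one substrate. The catalyst chosen is dirhodium tetrakis[N-phthaloyl-(R)-tert-leucinate], Rh2(R-PTTL)4. The forward reaction must pick one of the two enantiotopic hydrogens of the O–CH2 group; its cis outcome does not matter, because the next step inverts C3.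

**Diazo ester (7 ⇒ 6 ⇒ 5 ⇒ 4).** Diazo transfer relates 7 to arylacetate 6. The arylacetate is traced to aldehyde 4 by a one-carbon homologation through enol ether 5. This homologation avoids strong acid, because the aryl dialkoxybenzyl ether of 4 is acid-labile.

**Diaryl ether (4 ⇒ 2 + 3, 2 ⇐ 1).** The O–CH2 bond is cut to 5-bromo-2-hydroxy-3-methoxybenzaldehyde 3 and benzylic chloride 2. Chloride 2 comes from commercial alcohol 1, the reduction product of O-benzylvanillin. Both ring precursors are thus commodity vanillin-type aromatics, and the bromine of 3 is already para to the phenol oxygen.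

## Roads not taken

**Alternative 1:** Ring C is cut at both O1–C2 and C2–C3. The forward step is a [4+1] annulation: a base-generated ortho-quinone methide of ring B takes up a sulfonium benzylide carrying ring A, and the phenoxide then displaces the sulfide to give the trans product A1.
- Merits: it is convergent and forms two bonds at once. It gives trans directly, and C3 is already at alcohol oxidation level, so epimerisation and reduction both disappear.
- Weak points: the absolute configuration would rest on a stoichiometric chiral sulfide with a semi-stabilised, electron-rich benzylide, a combination with less support than carbonyl-stabilised ylides. Para-alkoxybenzyl sulfonium salts lose the sulfide easily. The quinone methide carries a β-benzyloxyalkylidene terminus that can tautomerise or eliminate, and three oxygen donors on ring B make it a weak electrophile. The allyl group of A1 still needs hydroboration.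
- Comparison: after ring formation this road is shorter and cleaner in redox terms. The chosen plan sets against it a catalytic source of chirality with close precedent, acting within one molecule.

**Alternative 2:** The cuts are C3–C3a and O1–C7a. A ring B aryl iodide with one free ortho position is joined to an enantioenriched cis-epoxide bearing ring A and an acyloxymethyl group. A palladium/strained-alkene relay (Catellani type) alkylates the ortho position with inversion at the epoxide carbon, and the alkoxide then couples at the ipso carbon to give A2.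
- Merits: it is the most convergent road. The full chain is in place, cis-epoxide maps onto trans product automatically, and the ester protecting groups come off with base, so no hydrogenolysis is needed near the C2–O1 bond. That is a real advantage.
- Weak points: this annulation is established mainly for terminal epoxides. Here the palladacycle must attack the more hindered, non-benzylic carbon of an internal epoxide. The benzylic C–O bond of an electron-rich aryl epoxide ionises readily under heat and base, which risks regiochemical leakage, rearrangement to carbonyl compounds and loss of stereochemical fidelity. The cis-epoxide itself is not trivial to make in high enantiopurity.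
- Comparison: if it worked it would be about half the length of the chosen plan. The chosen plan offers precedent on its own substrate class and a stereochemical outcome that does not depend on a clean displacement at a hindered centre.

**Alternative 3:** Only O1–C2 is cut. A 1,2-diarylpropane-1,3-diol with the ring B phenol masked as an acetal ether is treated with methanolic acid. The acid unmasks the phenol and ionises the benzylic alcohol of either epimer to a para-alkoxybenzyl cation, which the phenol captures trans to the C3 substituent to give A3.
- Merits: this is the classical, robust closure for the neolignan class. It is stereoconvergent at C2, so only C3 has to be set, for example by an auxiliary-controlled aldol (Evans type) and reduction. No diazo compound or carbene is involved, and A3 already carries the free C3 alcohol.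
- Weak points: the chirality comes from a stoichiometric auxiliary that must be attached and removed. The C3 centre is epimerisable until reduction. The cation can be diverted by solvent or by the primary alcohol, and trans selectivity is good but not guaranteed to be complete. The allyl group and the free alcohol then need the same differentiation as in the chosen plan.
- Comparison: in reliability of ring closure this road is at least equal and arguably safer. The chosen plan sets against it catalytic asymmetry that forms both centres in one step, no auxiliary steps, and an aryl bromide for late chain installation. The price is diazo handling and an epimerisation–reduction pair.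

Key step: step 6

Assumption (sense of induction): in the closest analogues the S-configured phthaloyl-tert-leucinate catalyst is taken to give the (2R,3S)-cis ester, so the (2S,3R) ester needed here is assigned to the antipode Rh2(R-PTTL)4; should the sense on this substrate be the opposite, the S-configured catalyst replaces it and nothing else changes.

Assumption (form of the target): the sulfate is carried as its sodium salt (16, 17) and the hydrogen sulfate as drawn is released only in the last work-up; it is best stored as the salt.

## Route

Step 1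
Reactants: 1 [4-(benzyloxy)-3-methoxyphenyl]methanol
Product: 2 1-(benzyloxy)-4-(chloromethyl)-2-methoxybenzene
Conditions: SOCl2, DMF (cat.), CH2Cl2, 0 °C → rt; evaporate, use crude
Reagents that add atoms: thionyl chloride, ClS(Cl)=O
Why: Chlorodehydroxylation of an electron-rich benzylic alcohol through its chlorosulfite; the aryl benzyl ether tolerates the brief exposure to HCl, and the chloride is used crude because it solvolyses on silica.

Step 2
Reactants: 3 5-bromo-2-hydroxy-3-methoxybenzaldehyde, 2 1-(benzyloxy)-4-(chloromethyl)-2-methoxybenzene
Product: 4 2-{[4-(benzyloxy)-3-methoxyphenyl]methoxy}-5-bromo-3-methoxybenzaldehyde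
Conditions: K2CO3, KI (cat.), DMF, 60 °C
Reagents that add atoms: none
Why: Williamson ether synthesis; the salicylaldehyde-type phenol is acidic enough for K2CO3, iodide turns the chloride into the more reactive benzylic iodide in the flask (Finkelstein exchange), and the aldehyde and aryl bromide are untouched.

Step 3
Reactants: 4 2-{[4-(benzyloxy)-3-methoxyphenyl]methoxy}-5-bromo-3-methoxybenzaldehyde
Product: 5 2-{[4-(benzyloxy)-3-methoxyphenyl]methoxy}-5-bromo-1-methoxy-3-(2-methoxyethenyl)benzene (E/Z mixture)
Conditions: MeOCH2PPh3Cl, KOtBu, THF, 0 °C → rt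
Reagents that add atoms: (methoxymethyl)triphenylphosphonium chloride, COC[P+](c1ccccc1)(c1ccccc1)c1ccccc1.[Cl-]
Why: Wittig olefination of a non-enolisable aryl aldehyde with the non-stabilised methoxymethylidene ylide; the E/Z mixture is of no consequence because both isomers converge in step 4.

Step 4
Reactants: 5 2-{[4-(benzyloxy)-3-methoxyphenyl]methoxy}-5-bromo-1-methoxy-3-(2-methoxyethenyl)benzene
Product: 6 methyl 2-(2-{[4-(benzyloxy)-3-methoxyphenyl]methoxy}-5-bromo-3-methoxyphenyl)acetate
Conditions: pyridinium chlorochromate, 4 Å MS, CH2Cl2, rt
Reagents that add atoms: pyridinium chlorochromate, [O-][Cr](=O)(=O)Cl.c1cc[nH+]cc1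
Why: Chlorochromate oxidation of an enol ether to an ester: protonation at the aryl-bearing carbon gives an oxocarbenium ion, chlorochromate adds, and the chromate ester collapses to the methyl ester; no strong acid is present, so the acid-labile dialkoxybenzyl aryl ether is spared.

Step 5
Reactants: 6 methyl 2-(2-{[4-(benzyloxy)-3-methoxyphenyl]methoxy}-5-bromo-3-methoxyphenyl)acetate
Product: 7 methyl 2-(2-{[4-(benzyloxy)-3-methoxyphenyl]methoxy}-5-bromo-3-methoxyphenyl)-2-diazoacetate
Conditions: 4-acetamidobenzenesulfonyl azide, DBU, MeCN, 0 °C → rt
Reagents that add atoms: 4-acetamidobenzenesulfonyl azide, CC(=O)Nc1ccc(cc1)S(=O)(=O)N=[N+]=[N-]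
Why: Regitz diazo transfer; DBU deprotonates the benzylic α-carbon, the enolate takes N2 from the sulfonyl azide and the sulfonamide leaves; arylacetates with ortho-alkoxy groups are standard substrates, and bromide and ethers are inert.

Step 6
Reactants: 7 methyl 2-(2-{[4-(benzyloxy)-3-methoxyphenyl]methoxy}-5-bromo-3-methoxyphenyl)-2-diazoacetate
Product: 8 methyl (2S,3R)-2-[4-(benzyloxy)-3-methoxyphenyl]-5-bromo-7-methoxy-2,3-dihydro-1-benzofuran-3-carboxylate (cis)
Conditions: Rh2(R-PTTL)4 (1 mol %), 4 Å MS, toluene, −78 → −60 °C
Reagents that add atoms: none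
Why: The diazo ester loses N2 on the divalent-rhodium paddlewheel to give a donor–acceptor carbene (ring B as donor, ester as acceptor). The carbene inserts into one of the two enantiotopic C–H bonds of the O–CH2 group through a concerted, asynchronous three-centre transition state with hydride-transfer character, the developing positive charge at C2 being stabilised by O1 and the para-oxygenated ring A. The closest known reaction type is the enantioselective intramolecular C–H insertion of methyl 2-(2-benzyloxyaryl)-2-diazoacetates with dirhodium phthalimido-amino-acid carboxylates, which gives cis-2-aryl-2,3-dihydrobenzofuran-3-carboxylates. Ring C closes by a 1,5-insertion that forms C2–C3 through a five-membered cyclic transition state; the O–CH2 group is the only C–H site at that distance, since the methoxy and distal benzyloxy hydrogens are out of reach. C2 is fixed by the chiral catalyst, whose phthalimido walls decide which hydrogen of O–CH2 is replaced. C3 is set at the same moment, cis to the C2 aryl, as the kinetic result of the insertion geometry, and step 7 inverts it. The step needs enantiotopic-hydrogen selection (low temperature, non-coordinating toluene) and insertion ahead of carbene dimerisation or attack on the electron-rich rings, which the activated intramolecular pathway should secure. The aryl bromide is not touched by dirhodium carbenes.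

Step 7
Reactants: 8 methyl (2S,3R)-2-[4-(benzyloxy)-3-methoxyphenyl]-5-bromo-7-methoxy-2,3-dihydro-1-benzofuran-3-carboxylate
Product: 9 methyl (2S,3S)-2-[4-(benzyloxy)-3-methoxyphenyl]-5-bromo-7-methoxy-2,3-dihydro-1-benzofuran-3-carboxylate (trans)
Conditions: NaOMe (0.3 equiv), MeOH/THF, 0 °C → rt
Reagents that add atoms: none
Why: Thermodynamic epimerisation of C3 through the ester enolate places the ester trans to the C2 aryl; C2 is not acidic, and β-elimination of O1 is stereoelectronically disfavoured because the C2–O1 bond lies in the ring plane, orthogonal to the enolate π system (the reverse of a 5-endo-trig closure), so the C2 configuration should be retained. Methoxide in methanol makes ester exchange degenerate.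

Step 8
Reactants: 9 methyl (2S,3S)-2-[4-(benzyloxy)-3-methoxyphenyl]-5-bromo-7-methoxy-2,3-dihydro-1-benzofuran-3-carboxylate
Product: 10 {(2S,3R)-2-[4-(benzyloxy)-3-methoxyphenyl]-5-bromo-7-methoxy-2,3-dihydro-1-benzofuran-3-yl}methanol (trans)
Conditions: LiBH4, THF, 0 °C → rt
Reagents that add atoms: none
Why: Chemoselective borohydride reduction of the ester; aryl bromide and ethers are inert, and once reduced C3 is no longer epimerisable (the descriptor changes from S to R only through the priority change at C3).

Step 9
Reactants: 10 {(2S,3R)-2-[4-(benzyloxy)-3-methoxyphenyl]-5-bromo-7-methoxy-2,3-dihydro-1-benzofuran-3-yl}methanol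
Product: 11 (2S,3R)-2-[4-(benzyloxy)-3-methoxyphenyl]-3-[(benzyloxy)methyl]-5-bromo-7-methoxy-2,3-dihydro-1-benzofuran
Conditions: NaH, BnBr, Bu4NI (cat.), DMF, 0 °C → rt
Reagents that add atoms: benzyl bromide, BrCc1ccccc1
Why: Williamson O-benzylation of the primary alkoxide; it puts the C3 alcohol under the same hydrogenolysable group as the phenol and so distinguishes it from the chain alcohol that comes later.

Step 10
Reactants: 11 (2S,3R)-2-[4-(benzyloxy)-3-methoxyphenyl]-3-[(benzyloxy)methyl]-5-bromo-7-methoxy-2,3-dihydro-1-benzofuran, 12 tert-butyl(dimethyl)(prop-2-en-1-yloxy)silane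
Product: 14 (2S,3R)-2-[4-(benzyloxy)-3-methoxyphenyl]-3-[(benzyloxy)methyl]-5-{3-[tert-butyl(dimethyl)silyloxy]propyl}-7-methoxy-2,3-dihydro-1-benzofuran, via [3-(9-borabicyclo[3.3.1]nonan-9-yl)propoxy](tert-butyl)dimethylsilane 13 (not isolated)
Conditions: 12, 9-BBN-H, THF, 0 °C → rt; then 11, PdCl2(dppf)·CH2Cl2 (5 mol %), aq K3PO4, DMF, 60 °C
Reagents that add atoms: none
Why: Anti-Markovnikov hydroboration of the terminal alkene with 9-BBN followed by B-alkyl Suzuki–Miyaura coupling; the base-activated alkylborane transmetallates to the arylpalladium bromide and the wide-bite-angle dppf ligand favours reductive elimination over β-hydride elimination. Benzyl and silyl ethers and both stereocentres are untouched.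

Step 11
Reactants: 14 (2S,3R)-2-[4-(benzyloxy)-3-methoxyphenyl]-3-[(benzyloxy)methyl]-5-{3-[tert-butyl(dimethyl)silyloxy]propyl}-7-methoxy-2,3-dihydro-1-benzofuran
Product: 15 3-{(2S,3R)-2-[4-(benzyloxy)-3-methoxyphenyl]-3-[(benzyloxy)methyl]-7-methoxy-2,3-dihydro-1-benzofuran-5-yl}propan-1-ol
Conditions: Bu4NF, THF, 0 °C → rt
Reagents that add atoms: none
Why: Fluoride-driven cleavage of the primary silyl ether (strong Si–F bond); benzyl and aryl ethers are inert, so the chain alcohol becomes the only free hydroxyl.

Step 12
Reactants: 15 3-{(2S,3R)-2-[4-(benzyloxy)-3-methoxyphenyl]-3-[(benzyloxy)methyl]-7-methoxy-2,3-dihydro-1-benzofuran-5-yl}propan-1-ol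
Product: 16 sodium 3-{(2S,3R)-2-[4-(benzyloxy)-3-methoxyphenyl]-3-[(benzyloxy)methyl]-7-methoxy-2,3-dihydro-1-benzofuran-5-yl}propyl sulfate
Conditions: SO3·pyridine, pyridine, rt; then aq NaHCO3
Reagents that add atoms: sulfur trioxide–pyridine complex, [O-]S(=O)(=O)[n+]1ccccc1; sodium hydrogen carbonate, [Na+].OC([O-])=O
Why: O-Sulfation of the only free (primary) alcohol with the amine-moderated SO3 complex; the basic medium protects the acid-sensitive C2–O1 bond and hydrogen carbonate exchanges pyridinium for sodium.

Step 13
Reactants: 16 sodium 3-{(2S,3R)-2-[4-(benzyloxy)-3-methoxyphenyl]-3-[(benzyloxy)methyl]-7-methoxy-2,3-dihydro-1-benzofuran-5-yl}propyl sulfate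
Product: 18 3-[(2S,3R)-2-(4-hydroxy-3-methoxyphenyl)-3-(hydroxymethyl)-7-methoxy-2,3-dihydro-1-benzofuran-5-yl]propyl hydrogen sulfate, via sodium salt of the target 17 (not isolated)
Conditions: H2 (1 atm), 10% Pd/C, MeOH, rt; filter; then aq HCl (1 equiv), 0 °C, reversed-phase (C18) desalting, lyophilise
Reagents that add atoms: none
Why: Heterogeneous hydrogenolysis of both benzyl ethers (the aryl ether quickly, the primary alkyl ether more slowly); a sulfate monoester salt is inert to H2 on palladium, and neutral methanol at ambient pressure is chosen to spare the C2–O1 bond. Cold protonation with one equivalent of acid releases the hydrogen sulfate; if C2–O1 ionised reversibly, the untouched C3 centre would steer re-closure back to trans.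

## Compound list

1 | [4-(benzyloxy)-3-methoxyphenyl]methanol | COc1cc(CO)ccc1OCc1ccccc1 | starting material
2 | 1-(benzyloxy)-4-(chloromethyl)-2-methoxybenzene | COc1cc(CCl)ccc1OCc1ccccc1 | intermediate
3 | 5-bromo-2-hydroxy-3-methoxybenzaldehyde | COc1cc(Br)cc(C=O)c1O | starting material
4 | 2-{[4-(benzyloxy)-3-methoxyphenyl]methoxy}-5-bromo-3-methoxybenzaldehyde | COc1cc(Br)cc(C=O)c1OCc1ccc(OCc2ccccc2)c(OC)c1 | intermediate
5 | 2-{[4-(benzyloxy)-3-methoxyphenyl]methoxy}-5-bromo-1-methoxy-3-(2-methoxyethenyl)benzene (E/Z mixture) | COC=Cc1cc(Br)cc(OC)c1OCc1ccc(OCc2ccccc2)c(OC)c1 | intermediate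
6 | methyl 2-(2-{[4-(benzyloxy)-3-methoxyphenyl]methoxy}-5-bromo-3-methoxyphenyl)acetate | COC(=O)Cc1cc(Br)cc(OC)c1OCc1ccc(OCc2ccccc2)c(OC)c1 | intermediate
7 | methyl 2-(2-{[4-(benzyloxy)-3-methoxyphenyl]methoxy}-5-bromo-3-methoxyphenyl)-2-diazoacetate | COC(=O)C(=[N+]=[N-])c1cc(Br)cc(OC)c1OCc1ccc(OCc2ccccc2)c(OC)c1 | intermediate
8 | methyl (2S,3R)-2-[4-(benzyloxy)-3-methoxyphenyl]-5-bromo-7-methoxy-2,3-dihydro-1-benzofuran-3-carboxylate (cis) | COc1cc([C@H]2Oc3c(OC)cc(Br)cc3[C@H]2C(=O)OC)ccc1OCc1ccccc1 | intermediate
9 | methyl (2S,3S)-2-[4-(benzyloxy)-3-methoxyphenyl]-5-bromo-7-methoxy-2,3-dihydro-1-benzofuran-3-carboxylate (trans) | COc1cc([C@H]2Oc3c(OC)cc(Br)cc3[C@@H]2C(=O)OC)ccc1OCc1ccccc1 | intermediate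
10 | {(2S,3R)-2-[4-(benzyloxy)-3-methoxyphenyl]-5-bromo-7-methoxy-2,3-dihydro-1-benzofuran-3-yl}methanol (trans) | COc1cc([C@H]2Oc3c(OC)cc(Br)cc3[C@@H]2CO)ccc1OCc1ccccc1 | intermediate
11 | (2S,3R)-2-[4-(benzyloxy)-3-methoxyphenyl]-3-[(benzyloxy)methyl]-5-bromo-7-methoxy-2,3-dihydro-1-benzofuran | COc1cc([C@H]2Oc3c(OC)cc(Br)cc3[C@@H]2COCc2ccccc2)ccc1OCc1ccccc1 | intermediate
12 | tert-butyl(dimethyl)(prop-2-en-1-yloxy)silane | C=CCO[Si](C)(C)C(C)(C)C | starting material
13 | [3-(9-borabicyclo[3.3.1]nonan-9-yl)propoxy](tert-butyl)dimethylsilane | CC(C)(C)[Si](C)(C)OCCCB1C2CCCC1CCC2 | intermediate (not isolated)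
14 | (2S,3R)-2-[4-(benzyloxy)-3-methoxyphenyl]-3-[(benzyloxy)methyl]-5-{3-[tert-butyl(dimethyl)silyloxy]propyl}-7-methoxy-2,3-dihydro-1-benzofuran | COc1cc([C@H]2Oc3c(OC)cc(CCCO[Si](C)(C)C(C)(C)C)cc3[C@@H]2COCc2ccccc2)ccc1OCc1ccccc1 | intermediate
15 | 3-{(2S,3R)-2-[4-(benzyloxy)-3-methoxyphenyl]-3-[(benzyloxy)methyl]-7-methoxy-2,3-dihydro-1-benzofuran-5-yl}propan-1-ol | COc1cc([C@H]2Oc3c(OC)cc(CCCO)cc3[C@@H]2COCc2ccccc2)ccc1OCc1ccccc1 | intermediate
16 | sodium 3-{(2S,3R)-2-[4-(benzyloxy)-3-methoxyphenyl]-3-[(benzyloxy)methyl]-7-methoxy-2,3-dihydro-1-benzofuran-5-yl}propyl sulfate | COc1cc([C@H]2Oc3c(OC)cc(CCCOS(=O)(=O)[O-])cc3[C@@H]2COCc2ccccc2)ccc1OCc1ccccc1.[Na+] | intermediate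
17 | sodium 3-[(2S,3R)-2-(4-hydroxy-3-methoxyphenyl)-3-(hydroxymethyl)-7-methoxy-2,3-dihydro-1-benzofuran-5-yl]propyl sulfate | COc1cc([C@H]2Oc3c(OC)cc(CCCOS(=O)(=O)[O-])cc3[C@@H]2CO)ccc1O.[Na+] | intermediate (not isolated)
18 | 3-[(2S,3R)-2-(4-hydroxy-3-methoxyphenyl)-3-(hydroxymethyl)-7-methoxy-2,3-dihydro-1-benzofuran-5-yl]propyl hydrogen sulfate | COc1cc([C@H]2Oc3c(OC)cc(CCCOS(=O)(=O)O)cc3[C@@H]2CO)ccc1O | target

## Step count and least certain steps

Total step count: 13. Longest linear sequence: 13 steps (1 to 18); 3 enters at step 2 and 12 at step 10.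

**Step 6 (key step).** The most likely failure is poor discrimination between the two enantiotopic hydrogens. The 3-methoxy group next to the ether oxygen twists the O–CH2–aryl group out of the plane of ring B, and the very hydridic C–H makes the transition state early. Carbene dimerisation is a lesser risk.

Fallback: stereocontrol is moved from catalysis to resolution. Setting out from 7, decomposition with achiral Rh2(OAc)4 in CH2Cl2 should give the racemic cis-rich ester F1. NaOMe in MeOH equilibrates it to the racemic trans ester F2. Preparative chromatography on a chiral stationary phase separates the enantiomers, and the (2S,3S) enantiomer rejoins the route at 9.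

**Step 4.** The oxidant may cleave the electron-rich styrenyl double bond back to aldehyde 4, or the pyridinium salt may cause loss of the dialkoxybenzyl ether.

Fallback: a chromium-free and acid-free homologation. Setting out from 4, methylenation (Ph3P=CH2, THF) gives the styrene F3. Hydroboration–oxidation (9-BBN-H, then NaOH/H2O2) gives the 2-arylethanol F4. Oxidation with TEMPO/PhI(OAc)2 in aqueous MeCN gives the arylacetic acid F5. Methylation (MeI, K2CO3, DMF) returns to the route at 6.

**Step 10.** Oxidative addition to the electron-rich aryl bromide may be slow, leaving the alkylborane to protodeboronate or the alkylpalladium to undergo β-hydride elimination. The result would be reduced arene and recovered 11.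

Fallback: the palladium cycle is replaced by polar organometallic chemistry. Setting out from 11, bromine–lithium exchange (n-BuLi, THF, −78 °C) followed by BF3·OEt2-promoted opening of oxetane at −78 °C should give the 3-hydroxypropyl compound directly. It rejoins the route at 15, bypassing 14 and step 11.

**Step 13.** The primary alkyl benzyl ether cleaves slowly on an ionic substrate in methanol, and a long exposure invites reductive opening of the C2–O1 bond. The acidification may also cause partial solvolysis of the sulfate.

Fallback: the protecting-group logic is changed so that the sulfate never meets the catalyst and the last step is basic. Setting out from 14, hydrogenolysis (H2, Pd/C, EtOAc) is done on the neutral silyl ether, where over-reduced material can be removed on silica, to give the phenol–alcohol F6. Ac2O/pyridine gives the diacetate F7. HF·pyridine gives the chain alcohol F8. SO3·pyridine and then NaHCO3 give the diacetate sulfate F9. K2CO3 in MeOH removes both acetates and rejoins the route at 17, which is protonated as in step 13.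

## Further compounds

F1 | step 6 | racemic methyl cis-2-[4-(benzyloxy)-3-methoxyphenyl]-5-bromo-7-methoxy-2,3-dihydro-1-benzofuran-3-carboxylate (both enantiomers) | COc1cc([C@H]2Oc3c(OC)cc(Br)cc3[C@H]2C(=O)OC)ccc1OCc1ccccc1.COc1cc([C@@H]2Oc3c(OC)cc(Br)cc3[C@@H]2C(=O)OC)ccc1OCc1ccccc1
F2 | step 6 | racemic methyl trans-2-[4-(benzyloxy)-3-methoxyphenyl]-5-bromo-7-methoxy-2,3-dihydro-1-benzofuran-3-carboxylate (both enantiomers) | COc1cc([C@H]2Oc3c(OC)cc(Br)cc3[C@@H]2C(=O)OC)ccc1OCc1ccccc1.COc1cc([C@@H]2Oc3c(OC)cc(Br)cc3[C@H]2C(=O)OC)ccc1OCc1ccccc1
F3 | step 4 | 2-{[4-(benzyloxy)-3-methoxyphenyl]methoxy}-5-bromo-1-ethenyl-3-methoxybenzene | C=Cc1cc(Br)cc(OC)c1OCc1ccc(OCc2ccccc2)c(OC)c1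
F4 | step 4 | 2-(2-{[4-(benzyloxy)-3-methoxyphenyl]methoxy}-5-bromo-3-methoxyphenyl)ethan-1-ol | OCCc1cc(Br)cc(OC)c1OCc1ccc(OCc2ccccc2)c(OC)c1
F5 | step 4 | 2-(2-{[4-(benzyloxy)-3-methoxyphenyl]methoxy}-5-bromo-3-methoxyphenyl)acetic acid | OC(=O)Cc1cc(Br)cc(OC)c1OCc1ccc(OCc2ccccc2)c(OC)c1
F0 | step 10 | none | none
F6 | step 13 | 4-[(2S,3R)-5-{3-[tert-butyl(dimethyl)silyloxy]propyl}-3-(hydroxymethyl)-7-methoxy-2,3-dihydro-1-benzofuran-2-yl]-2-methoxyphenol | COc1cc([C@H]2Oc3c(OC)cc(CCCO[Si](C)(C)C(C)(C)C)cc3[C@@H]2CO)ccc1O
F7 | step 13 | 4-[(2S,3R)-3-(acetoxymethyl)-5-{3-[tert-butyl(dimethyl)silyloxy]propyl}-7-methoxy-2,3-dihydro-1-benzofuran-2-yl]-2-methoxyphenyl acetate | COc1cc([C@H]2Oc3c(OC)cc(CCCO[Si](C)(C)C(C)(C)C)cc3[C@@H]2COC(C)=O)ccc1OC(C)=O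
F8 | step 13 | 4-[(2S,3R)-3-(acetoxymethyl)-5-(3-hydroxypropyl)-7-methoxy-2,3-dihydro-1-benzofuran-2-yl]-2-methoxyphenyl acetate | COc1cc([C@H]2Oc3c(OC)cc(CCCO)cc3[C@@H]2COC(C)=O)ccc1OC(C)=O
F9 | step 13 | sodium 3-[(2S,3R)-3-(acetoxymethyl)-2-(4-acetoxy-3-methoxyphenyl)-7-methoxy-2,3-dihydro-1-benzofuran-5-yl]propyl sulfate | COc1cc([C@H]2Oc3c(OC)cc(CCCOS(=O)(=O)[O-])cc3[C@@H]2COC(C)=O)ccc1OC(C)=O.[Na+]
A1 | alternative 1 | (2S,3R)-5-allyl-2-[4-(benzyloxy)-3-methoxyphenyl]-3-[(benzyloxy)methyl]-7-methoxy-2,3-dihydro-1-benzofuran (trans) | COc1cc([C@H]2Oc3c(OC)cc(CC=C)cc3[C@@H]2COCc2ccccc2)ccc1OCc1ccccc1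
A2 | alternative 2 | {(2S,3R)-7-methoxy-2-[3-methoxy-4-(pivaloyloxy)phenyl]-5-[3-(triisopropylsilyloxy)propyl]-2,3-dihydro-1-benzofuran-3-yl}methyl pivalate (trans) | COc1cc([C@H]2Oc3c(OC)cc(CCCO[Si](C(C)C)(C(C)C)C(C)C)cc3[C@@H]2COC(=O)C(C)(C)C)ccc1OC(=O)C(C)(C)C
A3 | alternative 3 | {(2S,3R)-5-allyl-2-[4-(benzyloxy)-3-methoxyphenyl]-7-methoxy-2,3-dihydro-1-benzofuran-3-yl}methanol (trans) | COc1cc([C@H]2Oc3c(OC)cc(CC=C)cc3[C@@H]2CO)ccc1OCc1ccccc1
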